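**Retrosynthetic overview** (germacrane numbering: C1=C10 olefin, C4–C5 epoxide, C6 OH, C7 iPr, C8 ester)
1. Target 27 ⇒ site-selective C8 aroylation of the macrocyclic epoxy diol 25.
2. 25 ⇒ C9–C10 ring closure of acyclic dibromide 24 by nickel-electrocatalytic alkenyl bromide/alkyl bromide reductive coupling; all five stereocentres are already in place.
3. 24 ⇒ hydroxyl-directed epoxidation (C4, C5) and 1,3-syn reduction (C6) of enone 19; 19 ⇒ alkenyllithium from diene 16 + hydroxy lactone 5.
4. 5 ⇒ diethyl (2S,3S)-epoxysuccinate 1 + isopropyl Grignard (C7, C8); 16 ⇒ propyne carbocupration (Z C4=C5) + α-bromo-ylide Wittig (Z C1=C10).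
5. Ring order: oxirane of 1 opened → temporary γ-lactone 5 → C4–C5 oxirane → ten-membered carbocycle last.

Assumption: the SMILES is read literally (Z ring olefin, ring-cis (4R,5S)-epoxide), and diethyl (2S,3S)-oxirane-2,3-dicarboxylate is taken as a bought chiral ester (also two routine steps from diethyl D-tartrate).

**Step 1**
Reactants: 1 diethyl (2S,3S)-oxirane-2,3-dicarboxylate; 2 isopropylmagnesium chloride
Product: 3 diethyl (2S,3R)-2-hydroxy-3-(propan-2-yl)butanedioate
Conditions: iPrMgCl (1.3 equiv, slow addition), CuBr·SMe2 (10 mol%), THF, −45 °C; aq NH4Cl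
Reagents that add atoms: none
Why: copper-catalysed Grignard opening (SN2, inversion) of an ester-activated, C2-symmetric epoxide has no regiochemical issue and turns the bought trans-epoxide stereospecifically into the anti hydroxy/isopropyl pair (C8 retained, C7 by inversion).

**Step 2**
Reactants: 3
Product: 5 (3R,4S)-4-hydroxy-3-(propan-2-yl)oxolan-2-one, via dihydroxy ester 4 (not isolated)
Conditions: BH3·SMe2 (1.05 equiv), NaBH4 (5 mol%), THF, 0 → 23 °C; MeOH; then TsOH (cat.), CH2Cl2, 23 °C
Reagents that add atoms: none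
Why: hydroxyl-directed chemoselective borane reduction of the α-hydroxy ester only, then acid-catalysed γ-lactonisation onto the remaining ester; neither stereocentre is touched, giving the cis lactone.

**Step 3**
Reactants: 6 [2-(1,3-dioxan-2-yl)ethyl]magnesium bromide; 7 propyne
Product: 10 2-[(3Z)-4-iodo-3-methylbut-3-en-1-yl]-1,3-dioxane, via alkylcopper 8 (not isolated), via alkenylcopper 9 (not isolated)
Conditions: CuBr·SMe2 (1.0 equiv), THF/Et2O/Me2S, −45 °C; propyne (excess), −25 °C, 3 h; I2, −50 → 0 °C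
Reagents that add atoms: iodine, SMILES II
Why: Normant syn-carbocupration of propyne (alkyl to the internal carbon, copper to the terminus) followed by iodinolysis with retention gives the Z trisubstituted iodoalkene that becomes the ring-cis C4=C5 unit.

**Step 4**
Reactants: 10
Product: 11 (4Z)-5-iodo-4-methylpent-4-enal
Conditions: 2 M HCl, THF, 50 °C
Reagents that add atoms: water, SMILES O
Why: acid-catalysed acetal hydrolysis; the alkenyl iodide is inert and the olefin is not conjugated to the new carbonyl, so the geometry is kept.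

**Step 5**
Reactants: 11; 12 ethyl(triphenyl)phosphonium bromide
Product: 16 (1Z,5Z)-6-bromo-1-iodo-2-methylhepta-1,5-diene, via ethylidene ylide 13 (not isolated), via bromoethylphosphonium salt 14 (not isolated), via bromo ylide 15 (not isolated)
Conditions: 12, NaN(SiMe3)2, THF, 0 °C; Br2, −78 °C; NaN(SiMe3)2, −78 → −20 °C; then 11, −78 → 0 °C
Reagents that add atoms: bromine, SMILES BrBr
Why: Wittig olefination with an α-halo ylide (the bromo counterpart of the Stork–Zhao α-iodo-ylide olefination) places the aldehyde chain cis to halogen under kinetic control, giving the (Z)-2-bromoalk-2-ene that becomes C1=C10.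

**Step 6**
Reactants: 16; 5
Product: 19 (2S,3R,5Z,9Z)-10-bromo-1,2-dihydroxy-6-methyl-3-(propan-2-yl)undeca-5,9-dien-4-one, via lithium alkoxide 17 (not isolated), via alkenyllithium 18 (not isolated)
Conditions: 5, LiN(SiMe3)2 (1.0 equiv), THF, −78 °C; 16, n-BuLi (1.05 equiv), Et2O, −78 °C; combine, −78 °C, 1 h; aq NH4Cl at −78 °C; used at once
Reagents that add atoms: none
Why: iodine–lithium exchange is much faster at the alkenyl iodide than at the alkenyl bromide and keeps the Z geometry, and single organolithium addition to the lactone stops at the lithium hemiketalate (the β-alkoxide disfavours enolisation at C7), so the Z enone forms with C7 and C8 intact.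

**Step 7**
Reactants: 19
Product: 21 (2S,3S,4S,5Z,9Z)-10-bromo-6-methyl-3-(propan-2-yl)undeca-5,9-diene-1,2,4-triol, via boron chelate 20 (not isolated)
Conditions: Et2BOMe (2.2 equiv), THF/MeOH 4:1, −78 °C; NaBH4, −78 °C; AcOH, MeOH azeotrope
Reagents that add atoms: none
Why: Narasaka–Prasad reduction: the C8 borinate chelates the ketone in a half-chair with the isopropyl group equatorial and hydride adds axially (1,2 to the enone), setting C6 syn to the C8 hydroxyl and anti to isopropyl.

**Step 8**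
Reactants: 21
Product: 23 (2S,3S,4S,5Z,9Z)-1,10-dibromo-6-methyl-3-(propan-2-yl)undeca-5,9-diene-2,4-diol, via primary tosylate 22 (not isolated)
Conditions: TsCl (1.05 equiv), Bu2SnO (5 mol%), Et3N, CH2Cl2, 0 °C; then LiBr (5 equiv), acetone, 50 °C
Reagents that add atoms: lithium bromide, SMILES [Li+].[Br-]
Why: tin-catalysed regioselective sulfonylation of the primary hydroxyl of the 1,2-diol, then Finkelstein-type SN2 displacement at the primary carbon; the secondary carbinols are untouched.

**Step 9**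
Reactants: 23
Product: 24 (1R,2S,3S)-4-bromo-1-{(2S,3R)-3-[(3Z)-4-bromopent-3-en-1-yl]-3-methyloxiran-2-yl}-2-(propan-2-yl)butane-1,3-diol
Conditions: mCPBA (1.1 equiv), NaHCO3, CH2Cl2, −20 → 0 °C
Reagents that add atoms: 3-chloroperoxybenzoic acid, SMILES OOC(=O)c1cccc(Cl)c1
Why: hydroxyl-directed (Henbest) peracid epoxidation of a Z allylic alcohol: 1,3-allylic strain holds C6–H in the olefin plane, so the hydrogen-bonded peracid attacks the face carrying the hydroxyl and gives the threo (4R,5S) epoxy alcohol, ring-cis geometry coming from the Z olefin; the electron-poor bromoalkene does not react.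

**Step 10**
Reactants: 24
Product: 25 (1S,2R,3R,4R,6Z,10R)-6,10-dimethyl-3-(propan-2-yl)-11-oxabicyclo[8.1.0]undec-6-ene-2,4-diol
Conditions: NiBr2(dme) (20 mol%), 4,4′-di-tert-butyl-2,2′-bipyridine (22 mol%), NaI (25 mol%), Bu4NPF6, DMA, RVC cathode, Zn anode behind a frit (divided cell), 4 mA, 2.5 F/mol, 24 added over 10 h (final 2 mM), 25 °C
Reagents that add atoms: none
Why: Proposed new method: an intramolecular nickel-electrocatalytic cross-electrophile coupling closes the ten-membered ring at C9–C10 — cathodically generated zerovalent nickel inserts into the alkenyl C–Br bond with retention of the Z geometry, reduction to monovalent alkenylnickel lets it abstract halogen from the tethered primary C–Br bond (partly exchanged to iodide), the β-hydroxyalkyl radical returns to the same metal and trivalent nickel reductively eliminates, while the cis-epoxide and Z-olefin pre-fold the chain and slow addition at high dilution suppresses oligomers; no stereocentre is formed, and the closest known reaction type is the intermolecular nickel-catalysed (electro)reductive coupling of alkenyl bromides with primary alkyl halides and its small-ring cyclisations.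

**Step 11**
Reactants: 25; 26 3,4,5-trimethoxybenzoyl chloride
Product: 27 (1S,2R,3S,4R,6Z,10R)-2-hydroxy-6,10-dimethyl-3-(propan-2-yl)-11-oxabicyclo[8.1.0]undec-6-en-4-yl 3,4,5-trimethoxybenzoate (target)
Conditions: 26 (1.1 equiv), Et3N, DMAP (10 mol%), CH2Cl2, −20 °C
Reagents that add atoms: none
Why: DMAP-catalysed acylation under kinetic steric control: the C8 hydroxyl (next to a CH2) should react ahead of the C6 hydroxyl, which lies between the oxirane carbon and the isopropyl-bearing carbon and is hydrogen-bonded to the epoxide oxygen; no stereocentre is touched.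

**Compound list**
1 | diethyl (2S,3S)-oxirane-2,3-dicarboxylate | CCOC(=O)[C@H]1O[C@@H]1C(=O)OCC | starting material
2 | isopropylmagnesium chloride | CC(C)[Mg]Cl | starting material
3 | diethyl (2S,3R)-2-hydroxy-3-(propan-2-yl)butanedioate | CCOC(=O)[C@@H](O)[C@@H](C(C)C)C(=O)OCC | intermediate
4 | ethyl (2R,3S)-3,4-dihydroxy-2-(propan-2-yl)butanoate | CCOC(=O)[C@H](C(C)C)[C@H](O)CO | intermediate
5 | (3R,4S)-4-hydroxy-3-(propan-2-yl)oxolan-2-one (cis) | CC(C)[C@@H]1[C@H](O)COC1=O | intermediate
6 | [2-(1,3-dioxan-2-yl)ethyl]magnesium bromide | Br[Mg]CCC1OCCCO1 | starting material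
7 | propyne | CC#C | starting material
8 | [2-(1,3-dioxan-2-yl)ethyl]copper (MgBr2 complex) | [Cu]CCC1OCCCO1 | intermediate
9 | [(1Z)-4-(1,3-dioxan-2-yl)-2-methylbut-1-en-1-yl]copper | [Cu]/C=C(C)\CCC1OCCCO1 | intermediate
10 | 2-[(3Z)-4-iodo-3-methylbut-3-en-1-yl]-1,3-dioxane | I/C=C(C)\CCC1OCCCO1 | intermediate
11 | (4Z)-5-iodo-4-methylpent-4-enal | I/C=C(C)\CCC=O | intermediate
12 | ethyl(triphenyl)phosphonium bromide | CC[P+](c1ccccc1)(c1ccccc1)c1ccccc1.[Br-] | starting material
13 | ethylidene(triphenyl)phosphorane | CC=P(c1ccccc1)(c1ccccc1)c1ccccc1 | intermediate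
14 | (1-bromoethyl)(triphenyl)phosphonium bromide | CC(Br)[P+](c1ccccc1)(c1ccccc1)c1ccccc1.[Br-] | intermediate
15 | (1-bromoethylidene)(triphenyl)phosphorane | CC(Br)=P(c1ccccc1)(c1ccccc1)c1ccccc1 | intermediate
16 | (1Z,5Z)-6-bromo-1-iodo-2-methylhepta-1,5-diene | I/C=C(C)\CC/C=C(\Br)C | intermediate
17 | lithium (3S,4R)-5-oxo-4-(propan-2-yl)oxolan-3-olate | CC(C)[C@@H]1[C@H](O[Li])COC1=O | intermediate
18 | [(1Z,5Z)-6-bromo-2-methylhepta-1,5-dien-1-yl]lithium | [Li]/C=C(C)\CC/C=C(\Br)C | intermediate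
19 | (2S,3R,5Z,9Z)-10-bromo-1,2-dihydroxy-6-methyl-3-(propan-2-yl)undeca-5,9-dien-4-one | OC[C@@H](O)[C@@H](C(C)C)C(=O)/C=C(C)\CC/C=C(\Br)C | intermediate
20 | (2S,3R,5Z,9Z)-10-bromo-1,2-bis[(diethylboranyl)oxy]-6-methyl-3-(propan-2-yl)undeca-5,9-dien-4-one (boron chelate) | CCB(CC)OC[C@@H](OB(CC)CC)[C@@H](C(C)C)C(=O)/C=C(C)\CC/C=C(\Br)C | intermediate
21 | (2S,3S,4S,5Z,9Z)-10-bromo-6-methyl-3-(propan-2-yl)undeca-5,9-diene-1,2,4-triol | OC[C@@H](O)[C@@H](C(C)C)[C@@H](O)/C=C(C)\CC/C=C(\Br)C | intermediate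
22 | (2S,3S,4S,5Z,9Z)-10-bromo-2,4-dihydroxy-6-methyl-3-(propan-2-yl)undeca-5,9-dien-1-yl 4-methylbenzenesulfonate | Cc1ccc(cc1)S(=O)(=O)OC[C@@H](O)[C@@H](C(C)C)[C@@H](O)/C=C(C)\CC/C=C(\Br)C | intermediate
23 | (2S,3S,4S,5Z,9Z)-1,10-dibromo-6-methyl-3-(propan-2-yl)undeca-5,9-diene-2,4-diol | BrC[C@@H](O)[C@@H](C(C)C)[C@@H](O)/C=C(C)\CC/C=C(\Br)C | intermediate
24 | (1R,2S,3S)-4-bromo-1-{(2S,3R)-3-[(3Z)-4-bromopent-3-en-1-yl]-3-methyloxiran-2-yl}-2-(propan-2-yl)butane-1,3-diol | BrC[C@@H](O)[C@@H](C(C)C)[C@@H](O)[C@@H]1O[C@]1(C)CC/C=C(\Br)C | intermediate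
25 | (1S,2R,3R,4R,6Z,10R)-6,10-dimethyl-3-(propan-2-yl)-11-oxabicyclo[8.1.0]undec-6-ene-2,4-diol | O[C@@H]1C/C(C)=C\CC[C@@]2(C)O[C@H]2[C@H](O)[C@@H]1C(C)C | intermediate
26 | 3,4,5-trimethoxybenzoyl chloride | COc1cc(C(Cl)=O)cc(OC)c1OC | starting material
27 | (1S,2R,3S,4R,6Z,10R)-2-hydroxy-6,10-dimethyl-3-(propan-2-yl)-11-oxabicyclo[8.1.0]undec-6-en-4-yl 3,4,5-trimethoxybenzoate | COc1cc(C(=O)O[C@@H]2C/C(C)=C\CC[C@@]3(C)O[C@H]3[C@H](O)[C@@H]2C(C)C)cc(OC)c1OC | target

**Step count and risks**
Total steps: 11. Longest linear sequence: 9 steps (steps 3–11, from Grignard reagent 6); 8 steps from the chiral ester 1.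

Step 10 (the new electro-reductive ring closure; oligomerisation or hydrodebromination may win). The fallback uses known reactions only and closes the ring by olefin metathesis at C1=C10. It sets out from lactone 5 (as its alkoxide 17) and comes back at macrocycle 25. Normant carbocupration of propyne 7 with the organocopper from but-3-en-1-ylmagnesium bromide and CuBr·SMe2, then iodinolysis, gives (1Z)-1-iodo-2-methylhexa-1,5-diene F1. Iodine–lithium exchange and addition to 17 as in step 6 give dihydroxy enone F2. Narasaka–Prasad reduction gives triol F3. Primary tosylation and LiBr displacement as in step 8 give bromo diol F4. Excess isopropenylmagnesium bromide with catalytic CuI couples at C9 (by way of the magnesium alkoxide) to give triene diol F5. Hydroxyl-directed mCPBA epoxidation of the trisubstituted allylic olefin gives epoxy diol F6. Ring-closing metathesis of F6 with the second-generation Hoveyda–Grubbs catalyst (toluene, 80 °C, 1 mM) closes the ten-membered ring to 25, the Z ring olefin being the strain-favoured isomer.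

Step 11 (site-selectivity between the C8 and C6 hydroxyls rests on a steric argument only). The fallback differentiates the two by protecting groups. It sets out from 25 and comes back at target 27. Both hydroxyls are silylated (Et3SiOTf, 2,6-lutidine) to bis(triethylsilyl) ether F7. The less hindered C8 silyl ether is cleaved selectively (PPTS, MeOH, −10 °C) to mono-silyl ether F8, with over- or under-cleaved material recycled. Acylation of the now unique C8 hydroxyl with 26 gives silyl ester F9. HF·pyridine removes the C6 silyl group to give 27.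

Step 6 (single addition of a hindered alkenyllithium to an α-branched, enolisable hydroxy lactone; the product is also sensitive). The fallback goes through a Weinreb amide. It sets out from lactone 5 and comes back at ketone 19. Aminolysis of 5 with MeNH(OMe)·HCl and AlMe3 gives dihydroxy Weinreb amide F10. 2,2-Dimethoxypropane with PPTS gives acetonide F11. Alkenyllithium 18 adds once (stable chelated tetrahedral intermediate) to give enone acetonide F12. 80% aq AcOH at 23 °C removes the acetonide to give 19.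

**Further compounds**
F1 | step 10 | (1Z)-1-iodo-2-methylhexa-1,5-diene | I/C=C(C)\CCC=C
F2 | step 10 | (2S,3R,5Z)-1,2-dihydroxy-6-methyl-3-(propan-2-yl)deca-5,9-dien-4-one | OC[C@@H](O)[C@@H](C(C)C)C(=O)/C=C(C)\CCC=C
F3 | step 10 | (2S,3S,4S,5Z)-6-methyl-3-(propan-2-yl)deca-5,9-diene-1,2,4-triol | OC[C@@H](O)[C@@H](C(C)C)[C@@H](O)/C=C(C)\CCC=C
F4 | step 10 | (2S,3S,4S,5Z)-1-bromo-6-methyl-3-(propan-2-yl)deca-5,9-diene-2,4-diol | BrC[C@@H](O)[C@@H](C(C)C)[C@@H](O)/C=C(C)\CCC=C
F5 | step 10 | (4R,5R,6S,7Z)-2,8-dimethyl-5-(propan-2-yl)dodeca-1,7,11-triene-4,6-diol | C=C(C)C[C@@H](O)[C@@H](C(C)C)[C@@H](O)/C=C(C)\CCC=C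
F6 | step 10 | (1R,2R,3R)-1-[(2S,3R)-3-(but-3-en-1-yl)-3-methyloxiran-2-yl]-5-methyl-2-(propan-2-yl)hex-5-ene-1,3-diol | C=C(C)C[C@@H](O)[C@@H](C(C)C)[C@@H](O)[C@@H]1O[C@]1(C)CCC=C
F7 | step 11 | C6,C8-bis-O-(triethylsilyl) ether of 25 (ring stereocentres as in 25) | CC[Si](CC)(CC)O[C@@H]1C/C(C)=C\CC[C@@]2(C)O[C@H]2[C@H](O[Si](CC)(CC)CC)[C@@H]1C(C)C
F8 | step 11 | C6-O-(triethylsilyl) ether of 25 (C8 hydroxyl free) | O[C@@H]1C/C(C)=C\CC[C@@]2(C)O[C@H]2[C@H](O[Si](CC)(CC)CC)[C@@H]1C(C)C
F9 | step 11 | C6-O-(triethylsilyl) ether of 27 | COc1cc(C(=O)O[C@@H]2C/C(C)=C\CC[C@@]3(C)O[C@H]3[C@H](O[Si](CC)(CC)CC)[C@@H]2C(C)C)cc(OC)c1OC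
F10 | step 6 | (2R,3S)-3,4-dihydroxy-N-methoxy-N-methyl-2-(propan-2-yl)butanamide | CON(C)C(=O)[C@H](C(C)C)[C@H](O)CO
F11 | step 6 | (2R)-2-[(4S)-2,2-dimethyl-1,3-dioxolan-4-yl]-N-methoxy-N,3-dimethylbutanamide | CON(C)C(=O)[C@H](C(C)C)[C@H]1COC(C)(C)O1
F12 | step 6 | (3R,5Z,9Z)-10-bromo-3-[(4S)-2,2-dimethyl-1,3-dioxolan-4-yl]-2,6-dimethylundeca-5,9-dien-4-one | C/C(Br)=C/CC/C(C)=C\C(=O)[C@H](C(C)C)[C@H]1COC(C)(C)O1
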